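**Retrosynthetic overview**
- The target comes from its bis-MOM ether by acid deprotection; the (2S) enantiomer is selected from the racemic flavanone by a kinetic resolution (asymmetric transfer hydrogenation).
- The pyranone ring (ring C) is the only ring formed, and it is formed last, by intramolecular oxa-Michael addition of a 2'-hydroxychalcone.
- Key C–C bond: intermolecular Claisen–Schmidt aldol condensation of a prenylated acetophenone (ring A) with 4-(methoxymethoxy)benzaldehyde (ring B).
- The prenyl group is placed by aromatic Claisen rearrangement of a 1,1-dimethylallyl aryl ether, made from the mono-MOM ether of symmetric 2',6'-dihydroxy-4'-methoxyacetophenone.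
- Rings A and B are bought as the two benzenoid starting materials.

Assumption: 1 is purchased as a catalogue compound (otherwise it is made in one step by 4-O-methylation of phloroacetophenone).

**Step 1**
Reactants: 1 1-(2,6-dihydroxy-4-methoxyphenyl)ethanone
Product: 2 1-[2-hydroxy-4-methoxy-6-(methoxymethoxy)phenyl]ethanone
Conditions: MOMCl (1.1 equiv), iPr2NEt (1.5 equiv), CH2Cl2, 0 °C → rt
Reagents that add atoms: chloromethyl methyl ether (MOMCl), COCCl
Why: MOM ether formation (O-alkylation) on a symmetric diphenol gives one regioisomer and stops at the mono-ether, because the remaining OH is held in a strong hydrogen bond to the acetyl C=O.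

**Step 2**
Reactants: 2 1-[2-hydroxy-4-methoxy-6-(methoxymethoxy)phenyl]ethanone
Product: 3 1-[4-methoxy-2-(methoxymethoxy)-6-[(2-methylbut-3-yn-2-yl)oxy]phenyl]ethanone
Conditions: 3-chloro-3-methylbut-1-yne (2 equiv), DBU (2.5 equiv), CuCl2·2H2O (1 mol %), MeCN, 0 °C → rt
Reagents that add atoms: 3-chloro-3-methylbut-1-yne, CC(C)(Cl)C#C
Why: Copper-catalysed propargylic etherification (Godfrey type) puts a tertiary 1,1-dimethylpropargyl group on a hydrogen-bonded phenol, where a Williamson SN2 reaction is not possible.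

**Step 3**
Reactants: 3 1-[4-methoxy-2-(methoxymethoxy)-6-[(2-methylbut-3-yn-2-yl)oxy]phenyl]ethanone
Product: 4 1-[4-methoxy-2-(methoxymethoxy)-6-[(2-methylbut-3-en-2-yl)oxy]phenyl]ethanone
Conditions: H2 (1 atm), Lindlar catalyst (Pd/CaCO3, Pb), quinoline, EtOAc, rt, stopped after 1 equiv H2
Reagents that add atoms: none
Why: Lindlar semihydrogenation stops at the terminal alkene; the aryl ketone, MOM acetal and aryl ether are inert.

**Step 4**
Reactants: 4 1-[4-methoxy-2-(methoxymethoxy)-6-[(2-methylbut-3-en-2-yl)oxy]phenyl]ethanone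
Product: 6 1-[2-hydroxy-4-methoxy-6-(methoxymethoxy)-3-(3-methylbut-2-en-1-yl)phenyl]ethanone, via ortho-dienone 5 (not isolated)
Conditions: PhNEt2, 125 °C, 3 h, Ar
Reagents that add atoms: none
Why: Aromatic Claisen rearrangement ([3,3]-sigmatropic) can only go to C-3, since the other ortho carbon carries the acetyl group; allyl inversion turns the 1,1-dimethylallyl ether into a C-prenyl group, and the dienone re-aromatises to the chelated phenol.

**Step 5**
Reactants: 7 4-hydroxybenzaldehyde
Product: 8 4-(methoxymethoxy)benzaldehyde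
Conditions: MOMCl (1.2 equiv), iPr2NEt (1.5 equiv), CH2Cl2, 0 °C → rt
Reagents that add atoms: chloromethyl methyl ether (MOMCl), COCCl
Why: MOM ether formation masks the acidic 4-OH, which as a phenoxide would deactivate the aldehyde under the basic aldol conditions.

**Step 6**
Reactants: 6 1-[2-hydroxy-4-methoxy-6-(methoxymethoxy)-3-(3-methylbut-2-en-1-yl)phenyl]ethanone; 8 4-(methoxymethoxy)benzaldehyde
Product: 10 (E)-1-[2-hydroxy-4-methoxy-6-(methoxymethoxy)-3-(3-methylbut-2-en-1-yl)phenyl]-3-[4-(methoxymethoxy)phenyl]prop-2-en-1-one, via aldol adduct 9 (not isolated)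
Conditions: KOH (50 % aq, 10 equiv), EtOH, 0 °C → rt, 36 h, N2; then cold 1 M HCl to pH 5–6
Reagents that add atoms: none
Why: Claisen–Schmidt crossed aldol condensation: only the methyl ketone can enolise, the aldehyde cannot, and E1cB loss of water gives the conjugated (E)-enone; MOM ethers and the prenyl group are base-stable.

**Step 7**
Reactants: 10 (E)-1-[2-hydroxy-4-methoxy-6-(methoxymethoxy)-3-(3-methylbut-2-en-1-yl)phenyl]-3-[4-(methoxymethoxy)phenyl]prop-2-en-1-one
Product: 11 rac-7-methoxy-5-(methoxymethoxy)-2-[4-(methoxymethoxy)phenyl]-8-(3-methylbut-2-en-1-yl)chroman-4-one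
Conditions: NaOAc (10 equiv), EtOH, reflux, 24 h
Reagents that add atoms: none
Why: Intramolecular oxa-Michael addition (6-endo-trig) of the only free phenol, 2'-OH, closes the pyranone ring with the ring oxygen next to the prenylated carbon; C-2 is formed racemic here.

**Step 8**
Reactants: 11 rac-7-methoxy-5-(methoxymethoxy)-2-[4-(methoxymethoxy)phenyl]-8-(3-methylbut-2-en-1-yl)chroman-4-one
Product: 12 (2S)-7-methoxy-5-(methoxymethoxy)-2-[4-(methoxymethoxy)phenyl]-8-(3-methylbut-2-en-1-yl)chroman-4-one
Conditions: [Cp*RhCl((R,R)-TsDPEN)] (1 mol %), HCO2H/Et3N (1:1, 2 equiv), EtOAc, 35 °C, to 52–55 % conversion (chiral HPLC); SiO2 chromatography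
Reagents that add atoms: none
Why: Noyori–Ikariya asymmetric transfer hydrogenation used as a kinetic resolution: the (R,R)-catalyst forms (4R)-carbinols and can do so by the favoured axial hydride delivery only on the (2R)-ketone, which goes to the cis-(2R,4R)-flavan-4-ol, so the (2S)-ketone is left in high ee (at most 50 % yield) and the prenyl alkene is untouched.

**Step 9**
Reactants: 12 (2S)-7-methoxy-5-(methoxymethoxy)-2-[4-(methoxymethoxy)phenyl]-8-(3-methylbut-2-en-1-yl)chroman-4-one
Product: 14 (2S)-5-hydroxy-2-(4-hydroxyphenyl)-7-methoxy-8-(3-methylbut-2-en-1-yl)chroman-4-one (Mundulea flavanone B), via 5-hydroxy mono-MOM flavanone 13 (not isolated)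
Conditions: 3 M aq HCl/MeOH (1:4), 45 °C, 2–3 h
Reagents that add atoms: none
Why: Acid-catalysed acetal methanolysis removes both MOM groups (the chelated 5-O-MOM first); the prenyl group has no free ortho-OH to cyclise onto, and C-2 is stable in acid because flavanone racemisation needs base-induced ring opening.

**Compound list**
1 | 1-(2,6-dihydroxy-4-methoxyphenyl)ethanone | CC(=O)c1c(O)cc(OC)cc1O | starting material
2 | 1-[2-hydroxy-4-methoxy-6-(methoxymethoxy)phenyl]ethanone | CC(=O)c1c(O)cc(OC)cc1OCOC | intermediate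
3 | 1-[4-methoxy-2-(methoxymethoxy)-6-[(2-methylbut-3-yn-2-yl)oxy]phenyl]ethanone | CC(=O)c1c(OC(C)(C)C#C)cc(OC)cc1OCOC | intermediate
4 | 1-[4-methoxy-2-(methoxymethoxy)-6-[(2-methylbut-3-en-2-yl)oxy]phenyl]ethanone | CC(=O)c1c(OC(C)(C)C=C)cc(OC)cc1OCOC | intermediate
5 | 2-acetyl-5-methoxy-3-(methoxymethoxy)-6-(3-methylbut-2-en-1-yl)cyclohexa-2,4-dien-1-one (racemic, not isolated) | CC(=O)C1=C(OCOC)C=C(OC)C(CC=C(C)C)C1=O | intermediate
6 | 1-[2-hydroxy-4-methoxy-6-(methoxymethoxy)-3-(3-methylbut-2-en-1-yl)phenyl]ethanone | CC(=O)c1c(O)c(CC=C(C)C)c(OC)cc1OCOC | intermediate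
7 | 4-hydroxybenzaldehyde | O=Cc1ccc(O)cc1 | starting material
8 | 4-(methoxymethoxy)benzaldehyde | COCOc1ccc(C=O)cc1 | intermediate
9 | 3-hydroxy-1-[2-hydroxy-4-methoxy-6-(methoxymethoxy)-3-(3-methylbut-2-en-1-yl)phenyl]-3-[4-(methoxymethoxy)phenyl]propan-1-one (racemic, not isolated) | COCOc1ccc(C(O)CC(=O)c2c(O)c(CC=C(C)C)c(OC)cc2OCOC)cc1 | intermediate
10 | (E)-1-[2-hydroxy-4-methoxy-6-(methoxymethoxy)-3-(3-methylbut-2-en-1-yl)phenyl]-3-[4-(methoxymethoxy)phenyl]prop-2-en-1-one | COCOc1ccc(/C=C/C(=O)c2c(O)c(CC=C(C)C)c(OC)cc2OCOC)cc1 | intermediate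
11 | rac-7-methoxy-5-(methoxymethoxy)-2-[4-(methoxymethoxy)phenyl]-8-(3-methylbut-2-en-1-yl)chroman-4-one | COc1cc(OCOC)c2c(c1CC=C(C)C)OC(c1ccc(OCOC)cc1)CC2=O | intermediate
12 | (2S)-7-methoxy-5-(methoxymethoxy)-2-[4-(methoxymethoxy)phenyl]-8-(3-methylbut-2-en-1-yl)chroman-4-one | COc1cc(OCOC)c2c(c1CC=C(C)C)O[C@H](c1ccc(OCOC)cc1)CC2=O | intermediate
13 | (2S)-5-hydroxy-7-methoxy-2-[4-(methoxymethoxy)phenyl]-8-(3-methylbut-2-en-1-yl)chroman-4-one (not isolated) | COc1cc(O)c2c(c1CC=C(C)C)O[C@H](c1ccc(OCOC)cc1)CC2=O | intermediate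
14 | (2S)-5-hydroxy-2-(4-hydroxyphenyl)-7-methoxy-8-(3-methylbut-2-en-1-yl)chroman-4-one (Mundulea flavanone B) | COc1cc(O)c2c(c1CC=C(C)C)O[C@H](c1ccc(O)cc1)CC2=O | target

**Totals and risks**
Total step count: 9. Longest linear sequence: 8 steps (1 → 2 → 3 → 4 → 6 → 10 → 11 → 12 → 14); step 5 is a one-step side branch.

The three steps most likely to fail:

Step 2 (tertiary propargylation of a chelated phenol; it may stall or give C-alkylation). The fallback sets out from 2 and comes back at 4. Phenol 2 is O-allylated at the tertiary terminus by a Tsuji–Trost etherification with tert-butyl 2-methylbut-3-en-2-yl carbonate (Pd(PPh3)4 cat., THF, 0 °C). This gives the 1,1-dimethylallyl ether 4 directly and makes the semihydrogenation unnecessary; it makes no new compound (F0).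

Step 4 (the tertiary allyl aryl ether may ionise to phenol 2 and isoprene, or migrate further, instead of giving the ortho-Claisen product). The fallback sets out from 1 and comes back at 6. The symmetric diphenol 1 is C-prenylated on the ring (prenyl bromide, DBU, THF, 0 °C → rt; phenoxide C-alkylation, one C-regioisomer possible) to give 1-[2,6-dihydroxy-4-methoxy-3-(3-methylbut-2-en-1-yl)phenyl]ethanone F1. MOMCl/iPr2NEt at 0 °C then caps the less hindered OH, the one not flanked by the prenyl group, to give 6. The regiochemistry is checked by NOE between OCH2O and the lone aromatic H.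

Step 8 (the electron-rich, 5-alkoxy-substituted ketone may be reduced too slowly or with too low a selectivity factor). The fallback sets out from 11 and comes back at 12, and moves the resolution from the ketone to the alcohol. NaBH4 (MeOH/THF, 0 °C) reduces 11 by axial hydride delivery to racemic 2,4-cis-7-methoxy-5-(methoxymethoxy)-2-[4-(methoxymethoxy)phenyl]-8-(3-methylbut-2-en-1-yl)chroman-4-ol F2. Lipase-catalysed transesterification (Amano PS or CAL-B, vinyl acetate, MTBE, 35 °C) acylates the (4R)-alcohol (Kazlauskas rule) and leaves (2S,4S)-7-methoxy-5-(methoxymethoxy)-2-[4-(methoxymethoxy)phenyl]-8-(3-methylbut-2-en-1-yl)chroman-4-ol F3. After chromatography, F3 is reoxidised with Dess–Martin periodinane (NaHCO3, CH2Cl2, 0 °C) to 12.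

**Further compounds**
F0 | step 2 | none | none
F1 | step 4 | 1-[2,6-dihydroxy-4-methoxy-3-(3-methylbut-2-en-1-yl)phenyl]ethanone | CC(=O)c1c(O)cc(OC)c(CC=C(C)C)c1O
F2 | step 8 | racemic 2,4-cis-7-methoxy-5-(methoxymethoxy)-2-[4-(methoxymethoxy)phenyl]-8-(3-methylbut-2-en-1-yl)chroman-4-ol | COc1cc(OCOC)c2c(c1CC=C(C)C)OC(c1ccc(OCOC)cc1)CC2O
F3 | step 8 | (2S,4S)-7-methoxy-5-(methoxymethoxy)-2-[4-(methoxymethoxy)phenyl]-8-(3-methylbut-2-en-1-yl)chroman-4-ol | COc1cc(OCOC)c2c(c1CC=C(C)C)O[C@H](c1ccc(OCOC)cc1)C[C@@H]2O
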